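## Structural features

The target joins two 7-methoxycoumarin (2H-chromen-2-one) units to a 3,6-dimethylcyclohex-2-ene core. Ring A is bonded through its C6 directly to the allylic methine C1 of the cyclohexene; ring B is bonded through its C8 and an (E)-ethene-1,2-diyl bridge to the neighbouring quaternary carbon C6, which also carries a methyl group. C1 (S) and C6 (S) are contiguous stereocentres, with ring A on C1 cis to the styryl arm on C6; the only other stereochemical element is the E alkene. The fragile groups are the two coumarin lactones (hydroxide, hydride, hard carbon nucleophiles, light at C3=C4), the trisubstituted C2=C3 alkene (acid), the C1–H bond (allylic and benzylic) and the light-sensitive styryl alkene. The real difficulty is twofold: a quaternary carbon next to a tertiary one in one absolute configuration, and a bond from C1 to C6 of a 7-oxygenated coumarin, a position that electrophilic substitution does not reach because attack goes to C8. The benzene part of ring A is a resorcinol unit in which the cyclohexenyl-bearing C6 is ortho to the methoxy carbon C7 and para to the oxygen-bearing C8a. That is exactly the pattern written when a vinylketene combines with an alkoxyacetylene, and the key step uses it to grow ring A from a four-carbon chain already attached to C1.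

## Logic of the disconnections

37 to 33 and 36. The bond cut joins C8 of ring B to the alkene carbon. It is cut there because the vinyl group of 33 sits on a quaternary carbon: after aryl insertion the only β-hydrogen open to palladium is the benzylic one, so only the E alkene can form. The gain is that ring B enters complete and last, and never meets the photochemical or organometallic steps. The demand is a Heck coupling that tolerates an iodide with two ortho substituents, a neopentyl-type alkene and two lactones.

36 to 35 to 34. The C8–I and O–CH3 bonds are cut. Electrophilic attack on the phenoxide of 34 goes to C8, between the two oxygens; this selectivity is useless for ring A but right for ring B. The gain is a two-step coupling partner from a commodity phenol. The demand is clean mono-iodination.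

33 to 32, 31 and 30. The exocyclic C=CH2 bond is cut, then the oxidation level and the silyl group on the one-carbon arm at C6 are adjusted. The arm is carried as a neopentyl silyl ether because it must pass the photolysis, the phenol chemistry and the pyranone synthesis untouched. The gain is that no carbonyl group or alkene is present at C6 until it is needed. The demand is a methylenation that takes the aldehyde and not the lactone; the aldehyde carbon is attached to a quaternary centre and cannot epimerise.

30 to 28 to 26. The pyranone is cut at O1–C2 and C3=C4 (olefination and lactonisation) and then at C4–C4a (formyl group). The benzannulation leaves exactly the free phenol that becomes O1, and its only unhindered ortho position, para to the methoxy group, is the future C4a. The gain is a two-step pyranone synthesis without strong acid. The demand is formylation away from the position between the two oxygens and thermal E-to-Z isomerisation before ring closure.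

26 to 17 and 21 (key step). Four bonds of ring A are cut: C5–C6, C6–C7, C8–C8a and C4a–C8a. This reduces the whole benzene ring to an open-chain diazo enone on C1 (supplying C6, C8a, C5 and C4a) and a two-carbon alkyne (C8 and C7). The cut is made there because the ketene–ynol ether union fixes the resorcinol pattern by polarity alone, and because the C1–aryl bond then pre-exists as an ordinary C–C bond set in a sigmatropic step. The gain is one ring and four skeletal bonds in one operation with both stereocentres untouched. The demand is that vinyl migration outruns hydrogen shift from C1, that the ketene is captured by 21, and that nothing else in the molecule absorbs light or traps ketenes; hence the silyl ether and the absence of any coumarin at this stage.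

21 to 18. Two eliminations (methanol, then hydrogen chloride) are reversed; the volatile ynol ether is made just before use.

17 to 15, 14 and 13. The C=N2 bond is cut first; the enone has a single enolisable α-carbon, so diazo transfer is regiospecific. Next the bond between the carbonyl carbon and the vinyl group is cut (Grignard addition, then oxidation). The gain is a side chain reduced to a two-carbon aldehyde. The demand is enolisation of an unhindered vinyl ketone without conjugate addition.

13 to 12, 11 and 10. No skeletal bond is cut. The side-chain aldehyde is carried as a diethyl acetal and the acid is reduced and silylated, so only one silyl ether is ever present and no selective desilylation is needed. The demand is acetal hydrolysis that spares the silyl ether.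

10 to 7, and 7 to 6. The C1–C6 ring bond is cut as a [3,3] shift of a lactone ketene acetal, then the methyl group α to the lactone carbonyl is removed. The ring fixes the ketene acetal geometry and forces a boat transition state, so the E alkene gives the cis pair and the carbinol stereocentre gives the absolute sense. The gain is both stereocentres from one tertiary carbinol and a six-membered lactone. The demand is O-silylation, a pure E alkene and an enantiopure carbinol.

6 to 1 and 2. The bond between the carbinol carbon and the alkenyl carbon is cut, together with the lactone C–O bond. Syn hydrometalation of 1 gives the E alkenyl nucleophile and 2 supplies the ketone and the ester. The gain is two purchasable fragments. The demand is enantiofacial discrimination on a methyl ketone.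

## Other disconnections considered

Alternative 1: The cut runs through ring B, at the C8–alkene bond and the C7–O bond. Ring B comes from aryne A2, set free by fluoride (CsF) from silyl triflate A1, and both alkene carbons come from aldehyde A3. In the forward step the carbonyl oxygen of A3 should add to C7 of A2, the aryne carbon remote from the ring oxygen on C8a. The C8 anion then closes onto the carbonyl carbon, the four-membered ring opens to ortho-quinone methide A4, and a hydrogen shift from the neighbouring CH2 gives alkenylphenol A5. O-Methylation of A5 would give 37.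
- In favour: the regiochemistry on ring B is dictated by aryne polarisation and is the equal of the iodination in the chosen plan. The last C–C bond is made without palladium or a halogenated coumarin; on that point the alternative is the better.
- Against: A3 contains the whole left half (ring A and both stereocentres) plus one extra carbon on the quaternary centre, so it solves none of the real difficulties. Aryne insertions into enolisable aldehydes are capricious, A4 can be trapped by a second aryne or dimerise, and the mechanism does not enforce the E geometry.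
- Comparison: both plans are convergent at the same late bond. The chosen plan's syn insertion and syn elimination guarantee E; the alternative's pericyclic tautomerisation does not. In step count the alternative is longer (A1, homologation to A3, a final methylation).

Alternative 2: The cut is the C1–C6(ring A) bond together with a temporary ester link. Diene acid A6 (the isomer with the two methyl groups cis) is esterified with bromophenol A7 to give A8. A palladium-catalysed 6-exo carbopalladation (Pd(OAc)2 with a chiral bisphosphine to distinguish the two enantiotopic alkenes) would form the ring A–C1 bond, and syn β-hydride elimination towards the methyl-bearing carbon would give the cis-fused lactone A9.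
- In favour: ring A is bought, not built; the tether forces the cis relationship as reliably as the boat transition state of the chosen plan (equal). Both stereocentres would come from a single catalytic step and the sequence to A9 is much shorter (better in step economy; no diazo compound and no photolysis).
- Against: A9 carries a conjugated diene, and its disubstituted alkene must be reduced in the presence of the trisubstituted one and of the coumarin C3=C4 bond. The aryl ester lactone must then be reduced to the aldehyde level beside the coumarin lactone, and the freed 7-hydroxyl methylated. Enantioselectivity rests on an asymmetric Heck reaction of an aryl bromide, which is less predictable than chirality transfer from a carbinol.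
- Comparison: mechanistically this is migratory insertion against sigmatropic and electrocyclic steps. The alternative wins on length; the chosen plan wins on chemoselectivity after the key step.

Alternative 3: The cut is the C2=C3 alkene. Diene aldehyde A10, with a vinyl group on the future C1 and a 3-methylbut-3-enyl chain on the future C6, would close with a second-generation Grubbs catalyst to aldehyde A11, which is the same compound as 32.
- In favour: forming a six-membered trisubstituted alkene from a vinyl and a 1,1-disubstituted alkene is dependable. Ring A is present from the start, so no benzannulation and no photochemistry are needed (better on operational safety), and the endgame from 32 is shared (equal).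
- Against: the difficulty moves to A10, an acyclic aldehyde with a quaternary carbon next to a benzylic tertiary one. An acyclic ester-enolate Claisen would need geometry control of a ketene acetal with two similar α-substituents, which the ring-fused ketene acetal of the chosen plan has by construction. Allylic alkylation of an α-branched aldehyde controls the two centres independently and less surely, and the coumarin must survive those enolate steps.
- Comparison: structurally the alternative makes the stereodiad before the ring, the chosen plan makes both at once. The alternative could be shorter if A10 were available in one catalytic step, but its stereocontrol is weaker.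

Key step: step 11

Remarks on the chemistry:
- Cyclohexene numbering throughout: C1 carries ring A or its precursor chain, C2=C3 is the alkene, C3 and C6 carry the methyl groups, C6 is quaternary.
- Diazo ketone 17 is the 1-diazo-2-oxobut-3-en-1-yl isomer: the diazo carbon is bonded to C1 and the carbonyl carbon carries the vinyl group. Only this connectivity lets the vinyl group migrate to the ring-bearing carbon.
- The lactone-enolate Claisen rearrangement keeps the ring size: a six-membered lactone gives the six-membered carbocycle.
- C3 of lactone 7 and the carbinol carbon of 14 are carried as epimer mixtures, because both become trigonal later.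
- 4,4-Diethoxybut-1-yne (1) is assumed to be purchasable.

Step 1
Reactants: 1 4,4-diethoxybut-1-yne; 2 methyl 5-oxohexanoate
Product: 6 (6S)-6-[(1E)-4,4-diethoxybut-1-en-1-yl]-6-methyloxan-2-one, via alkenylzirconocene chloride 3 (not isolated), via alkenyl(methyl)zinc 4 (not isolated), via hydroxy ester 5 (not isolated)
Conditions: 1, Cp2Zr(H)Cl, CH2Cl2, rt; Me2Zn, PhMe, −78 °C; 2, Ti(Oi-Pr)4, C2-symmetric bis(hydroxycamphorsulfonamide) ligand of trans-cyclohexane-1,2-diamine (10 mol %, enantiomer for Re-face delivery), rt; then KOt-Bu (cat.), THF, 0 °C
Reagents that add atoms: none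
Why: Syn hydrozirconation fixes the E alkene; Zr-to-Zn transmetalation and titanium-catalysed asymmetric alkenylation of the methyl ketone should deliver the alkenyl group to the Re face and set the (S) tertiary carbinol. The alkoxide then closes the δ-lactone by transesterification.

Step 2
Reactants: 6 (6S)-6-[(1E)-4,4-diethoxybut-1-en-1-yl]-6-methyloxan-2-one
Product: 7 (6S)-6-[(1E)-4,4-diethoxybut-1-en-1-yl]-3,6-dimethyloxan-2-one (both C3 epimers)
Conditions: LiN(i-Pr)2, THF, −78 °C; MeI, −78 → −40 °C
Reagents that add atoms: iodomethane, CI
Why: Lactone enolate alkylation; at −78 °C the lithium enolate is methylated long before it can rearrange. The C3 configuration is irrelevant because this carbon is enolised again in step 3.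

Step 3
Reactants: 7 (6S)-6-[(1E)-4,4-diethoxybut-1-en-1-yl]-3,6-dimethyloxan-2-one
Product: 10 (1R,2S)-2-(2,2-diethoxyethyl)-1,4-dimethylcyclohex-3-ene-1-carboxylic acid, via silyl ketene acetal 8 (not isolated), via silyl ester 9 (not isolated)
Conditions: LiN(i-Pr)2, THF, −78 °C; TBSCl, DMPU, −78 °C → rt; PhMe, 100 °C; then K2CO3, MeOH/H2O, rt; NaH2PO4 to pH 5
Reagents that add atoms: none
Why: Ireland–Claisen rearrangement of a lactone silyl ketene acetal (lactone-enolate Claisen). The ring fixes the ketene acetal geometry and the two-carbon tether between the enolate carbon and the carbinol carbon enforces a boat transition state, so the E alkene places the acetal side chain cis to the carboxyl group. Suprafacial transfer from the (S) carbinol sets both new stereocentres as (1R,2S).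

Step 4
Reactants: 10 (1R,2S)-2-(2,2-diethoxyethyl)-1,4-dimethylcyclohex-3-ene-1-carboxylic acid
Product: 11 [(1R,2S)-2-(2,2-diethoxyethyl)-1,4-dimethylcyclohex-3-en-1-yl]methanol
Conditions: LiAlH4, THF, 0 °C → reflux; Fieser work-up
Reagents that add atoms: none
Why: Hydride reduction of a hindered carboxylic acid to the neopentyl alcohol; acetal and alkene are inert and no stereocentre is touched.

Step 5
Reactants: 11 [(1R,2S)-2-(2,2-diethoxyethyl)-1,4-dimethylcyclohex-3-en-1-yl]methanol
Product: 12 tert-butyl{[(1R,2S)-2-(2,2-diethoxyethyl)-1,4-dimethylcyclohex-3-en-1-yl]methoxy}dimethylsilane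
Conditions: TBSCl, imidazole, DMF, rt
Reagents that add atoms: tert-butyldimethylsilyl chloride, CC(C)(C)[Si](C)(C)Cl
Why: Standard silylation of a primary alcohol; the basic conditions leave the acetal intact.

Step 6
Reactants: 12 tert-butyl{[(1R,2S)-2-(2,2-diethoxyethyl)-1,4-dimethylcyclohex-3-en-1-yl]methoxy}dimethylsilane
Product: 13 {(1S,6R)-6-[(tert-butyldimethylsilyloxy)methyl]-3,6-dimethylcyclohex-2-en-1-yl}acetaldehyde
Conditions: SiO2, 10% aq. (CO2H)2, CH2Cl2, rt
Reagents that add atoms: water, O
Why: Mild acetal hydrolysis on wet silica with oxalic acid; the neopentyl silyl ether and the trisubstituted alkene should survive, and the aldehyde has no stereocentre at its α-carbon.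

Step 7
Reactants: 13 {(1S,6R)-6-[(tert-butyldimethylsilyloxy)methyl]-3,6-dimethylcyclohex-2-en-1-yl}acetaldehyde
Product: 14 1-{(1S,6R)-6-[(tert-butyldimethylsilyloxy)methyl]-3,6-dimethylcyclohex-2-en-1-yl}but-3-en-2-ol (both carbinol epimers)
Conditions: CH2=CHMgBr, THF, −78 °C; aq. NH4Cl
Reagents that add atoms: vinylmagnesium bromide, C=C[Mg]Br
Why: Grignard addition to an unhindered aldehyde; the new carbinol centre needs no control because it is oxidised in step 8.

Step 8
Reactants: 14 1-{(1S,6R)-6-[(tert-butyldimethylsilyloxy)methyl]-3,6-dimethylcyclohex-2-en-1-yl}but-3-en-2-ol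
Product: 15 1-{(1S,6R)-6-[(tert-butyldimethylsilyloxy)methyl]-3,6-dimethylcyclohex-2-en-1-yl}but-3-en-2-one
Conditions: Dess–Martin periodinane, NaHCO3, CH2Cl2, 0 °C
Reagents that add atoms: none
Why: Dess–Martin oxidation of an allylic alcohol under buffered, non-basic conditions, which suit a polymerisable vinyl ketone; the product is used at once.

Step 9
Reactants: 15 1-{(1S,6R)-6-[(tert-butyldimethylsilyloxy)methyl]-3,6-dimethylcyclohex-2-en-1-yl}but-3-en-2-one
Product: 17 1-diazo-1-{(1S,6R)-6-[(tert-butyldimethylsilyloxy)methyl]-3,6-dimethylcyclohex-2-en-1-yl}but-3-en-2-one, via trifluoroacetyl diketone 16 (not isolated)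
Conditions: LiN(SiMe3)2, THF, −78 °C (ketone added to base); CF3CO2CH2CF3, −78 °C; then MsN3, Et3N, H2O, MeCN, rt
Reagents that add atoms: methanesulfonyl azide, CS(=O)(=O)N=[N+]=[N-]
Why: Detrifluoroacetylative diazo transfer (Danheiser), the method designed for enolisable enones. The ketone has one enolisable α-carbon, so activation and diazo transfer are regiospecific, and the stereocentre at C1 is not enolisable.

Step 10
Reactants: 18 2-chloro-1,1-dimethoxyethane
Product: 21 methoxyethyne, via 1-chloro-2-methoxyethene 19 (not isolated), via sodium methoxyethynide 20 (not isolated)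
Conditions: NaNH2 (3 equiv), NH3(l), −33 °C; then aq. NH4Cl, −70 °C; distil into a cold trap (bp 23 °C), use at once
Reagents that add atoms: none
Why: Double base-induced elimination (methanol, then hydrogen chloride), the classical preparation of alkoxyacetylenes from haloacetals; the acetylide salt protects the product until the quench.

Step 11
Reactants: 17 1-diazo-1-{(1S,6R)-6-[(tert-butyldimethylsilyloxy)methyl]-3,6-dimethylcyclohex-2-en-1-yl}but-3-en-2-one; 21 methoxyethyne
Product: 26 4-{(1S,6R)-6-[(tert-butyldimethylsilyloxy)methyl]-3,6-dimethylcyclohex-2-en-1-yl}-3-methoxyphenol, via vinylketene 22 (not isolated), via 4-vinylcyclobutenone 23 (not isolated), via dienylketene 24 (not isolated), via cyclohexa-2,4-dienone 25 (not isolated)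
Conditions: 21 (4 equiv), ClCH2CH2Cl, hν (254 nm, quartz), 5–10 °C, until N2 evolution stops; then 80 °C, sealed tube
Reagents that add atoms: none
Why: Second-generation Danheiser benzannulation (photochemical Wolff rearrangement of an α-diazo enone in the presence of an alkoxyacetylene), applied here to a new substrate. Light expels N2 from 17 and the vinyl group migrates from the carbonyl carbon to the ring-bearing carbon, which forms C5–C6 and gives vinylketene 22. The electron-rich alkyne 21 adds to the ketene C=C bond in a polarity-controlled [2+2] cycloaddition: its CH carbon bonds to the ketene carbonyl carbon (C8–C8a) and its methoxy-bearing carbon to the ketene α-carbon (C6–C7), giving 23. Four-electron electrocyclic opening of 23 (by light during irradiation, by heat at 80 °C) gives dienylketene 24; only the isomer with ketene and vinyl cis can go on, and the other reverts through 23. Ring A is closed by a thermal, disrotatory six-electron electrocyclisation of 24 that forms C4a–C8a, and 25 tautomerises irreversibly to phenol 26. No stereocentre is created and no bond to C1 or C6 is broken; the step does need vinyl migration to be faster than a 1,2-hydrogen shift from C1–H, which direct irradiation and the high migratory aptitude of vinyl favour. The regiochemistry (cyclohexenyl carbon ortho to OMe, para to OH) follows from the polarity of the ketene–ynol ether pair, and the excess of 21 should capture 22 before it dimerises or acylates 26. The silyl ether, the trisubstituted alkene and the absence of any coumarin keep the rest of the molecule transparent and inert.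

Step 12
Reactants: 26 4-{(1S,6R)-6-[(tert-butyldimethylsilyloxy)methyl]-3,6-dimethylcyclohex-2-en-1-yl}-3-methoxyphenol
Product: 28 5-{(1S,6R)-6-[(tert-butyldimethylsilyloxy)methyl]-3,6-dimethylcyclohex-2-en-1-yl}-2-hydroxy-4-methoxybenzaldehyde, via 2-hydroxybenzyl alcohol 27 (not isolated)
Conditions: MgCl2, Et3N, (CH2O)n, MeCN, reflux
Reagents that add atoms: formaldehyde (as paraformaldehyde), C=O
Why: Magnesium-mediated ortho-formylation of a phenol (Casnati–Skattebøl): the magnesium phenoxide delivers formaldehyde to an ortho carbon and a second formaldehyde oxidises the benzyl alcohol by hydride transfer. The unhindered ortho position para to the methoxy group should react in preference to the one between the two oxygens.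

Step 13
Reactants: 28 5-{(1S,6R)-6-[(tert-butyldimethylsilyloxy)methyl]-3,6-dimethylcyclohex-2-en-1-yl}-2-hydroxy-4-methoxybenzaldehyde
Product: 30 6-{(1S,6R)-6-[(tert-butyldimethylsilyloxy)methyl]-3,6-dimethylcyclohex-2-en-1-yl}-7-methoxy-2H-chromen-2-one, via ethyl 2-hydroxycinnamate 29 (not isolated)
Conditions: Ph3P=CHCO2Et, PhNEt2, reflux
Reagents that add atoms: ethyl (triphenylphosphoranylidene)acetate, CCOC(=O)C=P(c1ccccc1)(c1ccccc1)c1ccccc1
Why: Wittig olefination with a stabilised ylide followed by thermal E-to-Z isomerisation and lactonisation, the standard route from salicylaldehydes to 3,4-unsubstituted coumarins. The medium is a weak base, so the silyl ether and the C1 stereocentre are not at risk.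

Step 14
Reactants: 30 6-{(1S,6R)-6-[(tert-butyldimethylsilyloxy)methyl]-3,6-dimethylcyclohex-2-en-1-yl}-7-methoxy-2H-chromen-2-one
Product: 31 6-[(1S,6R)-6-(hydroxymethyl)-3,6-dimethylcyclohex-2-en-1-yl]-7-methoxy-2H-chromen-2-one
Conditions: Bu4NF, AcOH, THF, rt → 40 °C
Reagents that add atoms: none
Why: Fluoride cleavage of the silyl ether; buffering with acetic acid keeps the medium from opening the lactone.

Step 15
Reactants: 31 6-[(1S,6R)-6-(hydroxymethyl)-3,6-dimethylcyclohex-2-en-1-yl]-7-methoxy-2H-chromen-2-one
Product: 32 (1R,2R)-2-(7-methoxy-2-oxo-2H-chromen-6-yl)-1,4-dimethylcyclohex-3-ene-1-carbaldehyde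
Conditions: Dess–Martin periodinane, NaHCO3, CH2Cl2, rt
Reagents that add atoms: none
Why: Dess–Martin oxidation of a neopentyl alcohol; the aldehyde is attached to a quaternary carbon and cannot epimerise. The descriptor change at the aryl-bearing carbon is a priority effect only.

Step 16
Reactants: 32 (1R,2R)-2-(7-methoxy-2-oxo-2H-chromen-6-yl)-1,4-dimethylcyclohex-3-ene-1-carbaldehyde
Product: 33 6-[(1S,6S)-6-ethenyl-3,6-dimethylcyclohex-2-en-1-yl]-7-methoxy-2H-chromen-2-one
Conditions: Ph3PCH3Br, KN(SiMe3)2, THF, −78 → 0 °C (1.2 equiv of ylide)
Reagents that add atoms: methyltriphenylphosphonium bromide, C[P+](c1ccccc1)(c1ccccc1)c1ccccc1.[Br-]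
Why: Wittig methylenation; the unstabilised ylide should react with the aldehyde far faster than with the conjugated lactone at low temperature and near-stoichiometric loading.

Step 17
Reactants: 34 7-hydroxy-2H-chromen-2-one
Product: 35 7-hydroxy-8-iodo-2H-chromen-2-one
Conditions: I2, KI, 20% aq. NH3, rt; acidify
Reagents that add atoms: iodine, II
Why: Electrophilic aromatic iodination of the phenoxide; attack goes to C8, the position between the two ring oxygens, and one equivalent of iodine limits di-iodination.

Step 18
Reactants: 35 7-hydroxy-8-iodo-2H-chromen-2-one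
Product: 36 8-iodo-7-methoxy-2H-chromen-2-one
Conditions: MeI, K2CO3, acetone, reflux
Reagents that add atoms: iodomethane, CI
Why: Williamson O-methylation of an acidic phenol under conditions that coumarins tolerate.

Step 19
Reactants: 33 6-[(1S,6S)-6-ethenyl-3,6-dimethylcyclohex-2-en-1-yl]-7-methoxy-2H-chromen-2-one; 36 8-iodo-7-methoxy-2H-chromen-2-one
Product: 37 6-[(1S,6S)-6-[(E)-2-(7-methoxy-2-oxo-2H-chromen-8-yl)ethenyl]-3,6-dimethylcyclohex-2-en-1-yl]-7-methoxy-2H-chromen-2-one
Conditions: Pd(OAc)2 (10 mol %), Bu4NCl, NaHCO3, DMF, 90 °C
Reagents that add atoms: none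
Why: Mizoroki–Heck coupling under Jeffery conditions: oxidative addition of the iodide to zerovalent palladium, syn insertion placing the aryl group on the terminal carbon, and syn β-hydride elimination from the only β-hydrogen, which can give only the E alkene. The stereocentres are remote from the reacting carbons.

## Compound list

1 | 4,4-diethoxybut-1-yne | C#CCC(OCC)OCC | starting material
2 | methyl 5-oxohexanoate | COC(=O)CCCC(C)=O | starting material
3 | chloridobis(cyclopentadienyl)[(1E)-4,4-diethoxybut-1-en-1-yl]zirconium | CCOC(OCC)C/C=C/[Zr](Cl)(C1C=CC=C1)C1C=CC=C1 | intermediate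
4 | [(1E)-4,4-diethoxybut-1-en-1-yl](methyl)zinc | CCOC(OCC)C/C=C/[Zn]C | intermediate
5 | methyl (5S,6E)-9,9-diethoxy-5-hydroxy-5-methylnon-6-enoate | COC(=O)CCC[C@](C)(O)/C=C/CC(OCC)OCC | intermediate
6 | (6S)-6-[(1E)-4,4-diethoxybut-1-en-1-yl]-6-methyloxan-2-one | O=C1CCC[C@@](C)(/C=C/CC(OCC)OCC)O1 | intermediate
7 | (6S)-6-[(1E)-4,4-diethoxybut-1-en-1-yl]-3,6-dimethyloxan-2-one (both C3 epimers) | CC1CC[C@@](C)(/C=C/CC(OCC)OCC)OC1=O | intermediate
8 | tert-butyl({(2S)-2-[(1E)-4,4-diethoxybut-1-en-1-yl]-2,5-dimethyl-3,4-dihydro-2H-pyran-6-yl}oxy)dimethylsilane | CC1=C(O[Si](C)(C)C(C)(C)C)O[C@](C)(/C=C/CC(OCC)OCC)CC1 | intermediate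
9 | tert-butyldimethylsilyl (1R,2S)-2-(2,2-diethoxyethyl)-1,4-dimethylcyclohex-3-ene-1-carboxylate | CCOC(OCC)C[C@H]1C=C(C)CC[C@@]1(C)C(=O)O[Si](C)(C)C(C)(C)C | intermediate
10 | (1R,2S)-2-(2,2-diethoxyethyl)-1,4-dimethylcyclohex-3-ene-1-carboxylic acid | CCOC(OCC)C[C@H]1C=C(C)CC[C@@]1(C)C(=O)O | intermediate
11 | [(1R,2S)-2-(2,2-diethoxyethyl)-1,4-dimethylcyclohex-3-en-1-yl]methanol | CCOC(OCC)C[C@H]1C=C(C)CC[C@@]1(C)CO | intermediate
12 | tert-butyl{[(1R,2S)-2-(2,2-diethoxyethyl)-1,4-dimethylcyclohex-3-en-1-yl]methoxy}dimethylsilane | CCOC(OCC)C[C@H]1C=C(C)CC[C@@]1(C)CO[Si](C)(C)C(C)(C)C | intermediate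
13 | {(1S,6R)-6-[(tert-butyldimethylsilyloxy)methyl]-3,6-dimethylcyclohex-2-en-1-yl}acetaldehyde | O=CC[C@H]1C=C(C)CC[C@@]1(C)CO[Si](C)(C)C(C)(C)C | intermediate
14 | 1-{(1S,6R)-6-[(tert-butyldimethylsilyloxy)methyl]-3,6-dimethylcyclohex-2-en-1-yl}but-3-en-2-ol (both carbinol epimers) | C=CC(O)C[C@H]1C=C(C)CC[C@@]1(C)CO[Si](C)(C)C(C)(C)C | intermediate
15 | 1-{(1S,6R)-6-[(tert-butyldimethylsilyloxy)methyl]-3,6-dimethylcyclohex-2-en-1-yl}but-3-en-2-one | C=CC(=O)C[C@H]1C=C(C)CC[C@@]1(C)CO[Si](C)(C)C(C)(C)C | intermediate
16 | 1,1,1-trifluorohex-5-ene-2,4-dione carrying at C3 the cyclohexenyl group of 15 (ring configuration as in 15; keto and enol forms) | C=CC(=O)C(C(=O)C(F)(F)F)[C@H]1C=C(C)CC[C@@]1(C)CO[Si](C)(C)C(C)(C)C | intermediate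
17 | 1-diazo-1-{(1S,6R)-6-[(tert-butyldimethylsilyloxy)methyl]-3,6-dimethylcyclohex-2-en-1-yl}but-3-en-2-one | C=CC(=O)C(=[N+]=[N-])[C@H]1C=C(C)CC[C@@]1(C)CO[Si](C)(C)C(C)(C)C | intermediate
18 | 2-chloro-1,1-dimethoxyethane (chloroacetaldehyde dimethyl acetal) | COC(CCl)OC | starting material
19 | 1-chloro-2-methoxyethene (E and Z) | COC=CCl | intermediate
20 | sodium methoxyethynide | COC#[C-].[Na+] | intermediate
21 | methoxyethyne (methoxyacetylene) | COC#C | intermediate
22 | 2-{(1S,6R)-6-[(tert-butyldimethylsilyloxy)methyl]-3,6-dimethylcyclohex-2-en-1-yl}buta-1,3-dien-1-one (vinylketene) | C=CC(=C=O)[C@H]1C=C(C)CC[C@@]1(C)CO[Si](C)(C)C(C)(C)C | intermediate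
23 | 4-ethenyl-3-methoxy-4-{(1S,6R)-6-[(tert-butyldimethylsilyloxy)methyl]-3,6-dimethylcyclohex-2-en-1-yl}cyclobut-2-en-1-one (both epimers at the ring C4) | COC1=CC(=O)C1(C=C)[C@H]1C=C(C)CC[C@@]1(C)CO[Si](C)(C)C(C)(C)C | intermediate
24 | (3Z)-3-methoxy-4-{(1S,6R)-6-[(tert-butyldimethylsilyloxy)methyl]-3,6-dimethylcyclohex-2-en-1-yl}hexa-1,3,5-trien-1-one (dienylketene) | O=C=C/C(OC)=C(\C=C)[C@H]1C=C(C)CC[C@@]1(C)CO[Si](C)(C)C(C)(C)C | intermediate
25 | 3-methoxy-4-{(1S,6R)-6-[(tert-butyldimethylsilyloxy)methyl]-3,6-dimethylcyclohex-2-en-1-yl}cyclohexa-2,4-dien-1-one | COC1=CC(=O)CC=C1[C@H]1C=C(C)CC[C@@]1(C)CO[Si](C)(C)C(C)(C)C | intermediate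
26 | 4-{(1S,6R)-6-[(tert-butyldimethylsilyloxy)methyl]-3,6-dimethylcyclohex-2-en-1-yl}-3-methoxyphenol | COc1cc(O)ccc1[C@H]1C=C(C)CC[C@@]1(C)CO[Si](C)(C)C(C)(C)C | intermediate
27 | 4-{(1S,6R)-6-[(tert-butyldimethylsilyloxy)methyl]-3,6-dimethylcyclohex-2-en-1-yl}-2-(hydroxymethyl)-5-methoxyphenol | COc1cc(O)c(CO)cc1[C@H]1C=C(C)CC[C@@]1(C)CO[Si](C)(C)C(C)(C)C | intermediate
28 | 5-{(1S,6R)-6-[(tert-butyldimethylsilyloxy)methyl]-3,6-dimethylcyclohex-2-en-1-yl}-2-hydroxy-4-methoxybenzaldehyde | COc1cc(O)c(C=O)cc1[C@H]1C=C(C)CC[C@@]1(C)CO[Si](C)(C)C(C)(C)C | intermediate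
29 | ethyl 3-(5-{(1S,6R)-6-[(tert-butyldimethylsilyloxy)methyl]-3,6-dimethylcyclohex-2-en-1-yl}-2-hydroxy-4-methoxyphenyl)prop-2-enoate (E, isomerising to Z) | CCOC(=O)C=Cc1cc([C@H]2C=C(C)CC[C@@]2(C)CO[Si](C)(C)C(C)(C)C)c(OC)cc1O | intermediate
30 | 6-{(1S,6R)-6-[(tert-butyldimethylsilyloxy)methyl]-3,6-dimethylcyclohex-2-en-1-yl}-7-methoxy-2H-chromen-2-one | COc1cc2oc(=O)ccc2cc1[C@H]1C=C(C)CC[C@@]1(C)CO[Si](C)(C)C(C)(C)C | intermediate
31 | 6-[(1S,6R)-6-(hydroxymethyl)-3,6-dimethylcyclohex-2-en-1-yl]-7-methoxy-2H-chromen-2-one | COc1cc2oc(=O)ccc2cc1[C@H]1C=C(C)CC[C@@]1(C)CO | intermediate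
32 | (1R,2R)-2-(7-methoxy-2-oxo-2H-chromen-6-yl)-1,4-dimethylcyclohex-3-ene-1-carbaldehyde | COc1cc2oc(=O)ccc2cc1[C@H]1C=C(C)CC[C@@]1(C)C=O | intermediate
33 | 6-[(1S,6S)-6-ethenyl-3,6-dimethylcyclohex-2-en-1-yl]-7-methoxy-2H-chromen-2-one | COc1cc2oc(=O)ccc2cc1[C@H]1C=C(C)CC[C@@]1(C)C=C | intermediate
34 | 7-hydroxy-2H-chromen-2-one (7-hydroxycoumarin) | O=c1ccc2ccc(O)cc2o1 | starting material
35 | 7-hydroxy-8-iodo-2H-chromen-2-one | O=c1ccc2ccc(O)c(I)c2o1 | intermediate
36 | 8-iodo-7-methoxy-2H-chromen-2-one | COc1ccc2ccc(=O)oc2c1I | intermediate
37 | 6-[(1S,6S)-6-[(E)-2-(7-methoxy-2-oxo-2H-chromen-8-yl)ethenyl]-3,6-dimethylcyclohex-2-en-1-yl]-7-methoxy-2H-chromen-2-one | COc1cc2oc(=O)ccc2cc1[C@H]1C=C(C)CC[C@@]1(C)/C=C/c1c(OC)ccc2ccc(=O)oc12 | target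

## Step count and least certain steps

Total step count: 19. Longest linear sequence: 16 steps (steps 1–9, 11–16 and 19); steps 10, 17 and 18 prepare the two side fragments.

Step 11 (key step). The most likely failure is a 1,2-hydrogen shift from the allylic C1–H to the carbene-like carbon during photolysis, competing with vinyl migration and diverting part of 17 to a conjugated dienone that never reaches 22. Slow capture of 22 by the volatile 21 would also allow ketene dimerisation and O-acylation of the phenol.
Fallback (sets out from 13, returns at 26): generate 22 without a diazo compound or a carbene. Directed aldol condensation of 13 with acetaldehyde should give (2E)-2-substituted but-2-enal F1; oxidation with NaClO2 (NaH2PO4, 2-methylbut-2-ene) should give (2E)-2-substituted but-2-enoic acid F2; oxalyl chloride should give (2E)-2-substituted but-2-enoyl chloride F3. Slow addition of F3 to Et3N and excess 21 effects 1,4-dehydrochlorination to the same vinylketene 22, which passes through 23, 24 and 25 to 26 on warming.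

Step 1. The most likely failure is incomplete enantiofacial discrimination between the methyl group and the unbranched alkyl chain of 2, that is, loss of enantiomeric purity; coordination of titanium by the ester or acetal could also favour the uncatalysed background addition.
Fallback (sets out from 10, returns at 10): classical resolution in place of catalyst control. Acid 10 of whatever enantiomeric purity is converted with 1-phenylethanamine (whichever enantiomer gives the less soluble salt with (1R,2S)-10) into 1-phenylethanaminium carboxylate F4, which is crystallised to constant rotation and acidified to return 10. Steps 2 and 3 are stereospecific, so nothing else changes.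

Step 9. The most likely failure is conjugate addition of the amide base or of the lithium enolate to the unhindered vinyl ketone, and anionic oligomerisation, before the enolate is trifluoroacetylated.
Fallback (sets out from 15, returns at 17): avoid the lithium enolate. Soft enolisation of 15 with Me3SiOTf and Et3N should give 2-(trimethylsilyloxy)diene F5; C-acylation of F5 with (CF3CO)2O gives 16, and MsN3, Et3N and water then give 17 as in step 9.

Step 19. The most likely failure is slow oxidative addition and slow alkene insertion, because the iodide has two ortho substituents and the alkene is neopentyl-like; this leaves time for reductive loss of iodine or for arylation of a coumarin C3=C4 bond.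
Fallback (sets out from 32, returns at 37): Takai-type olefination of 32 with Cl2CHB(pin), CrCl2 and LiI should give (E)-alkenylboronic ester F6; Suzuki–Miyaura coupling of F6 with 36 (PdCl2(dppf), K3PO4, dioxane/H2O) gives 37 and bypasses steps 16 and 19.

## Further compounds

F1 | step 11 | (2E)-2-{(1S,6R)-6-[(tert-butyldimethylsilyloxy)methyl]-3,6-dimethylcyclohex-2-en-1-yl}but-2-enal | C/C=C(/C=O)[C@H]1C=C(C)CC[C@@]1(C)CO[Si](C)(C)C(C)(C)C
F2 | step 11 | (2E)-2-{(1S,6R)-6-[(tert-butyldimethylsilyloxy)methyl]-3,6-dimethylcyclohex-2-en-1-yl}but-2-enoic acid | C/C=C(/C(=O)O)[C@H]1C=C(C)CC[C@@]1(C)CO[Si](C)(C)C(C)(C)C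
F3 | step 11 | (2E)-2-{(1S,6R)-6-[(tert-butyldimethylsilyloxy)methyl]-3,6-dimethylcyclohex-2-en-1-yl}but-2-enoyl chloride | C/C=C(/C(=O)Cl)[C@H]1C=C(C)CC[C@@]1(C)CO[Si](C)(C)C(C)(C)C
F4 | step 1 | 1-phenylethanaminium (1R,2S)-2-(2,2-diethoxyethyl)-1,4-dimethylcyclohex-3-ene-1-carboxylate (amine stereochemistry not shown) | CCOC(OCC)C[C@H]1C=C(C)CC[C@@]1(C)C(=O)[O-].CC([NH3+])c1ccccc1
F5 | step 9 | 2-(trimethylsilyloxy)buta-1,3-diene carrying at C1 the cyclohexenyl group of 15 (ring configuration as in 15; enol ether geometry not defined) | C=CC(O[Si](C)(C)C)=C[C@H]1C=C(C)CC[C@@]1(C)CO[Si](C)(C)C(C)(C)C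
F6 | step 19 | 6-[(1S,6S)-3,6-dimethyl-6-[(E)-2-(4,4,5,5-tetramethyl-1,3,2-dioxaborolan-2-yl)ethenyl]cyclohex-2-en-1-yl]-7-methoxy-2H-chromen-2-one | COc1cc2oc(=O)ccc2cc1[C@H]1C=C(C)CC[C@@]1(C)/C=C/B1OC(C)(C)C(C)(C)O1
A1 | alternative 1 | 2-oxo-8-(trimethylsilyl)-2H-chromen-7-yl trifluoromethanesulfonate | C[Si](C)(C)c1c(OS(=O)(=O)C(F)(F)F)ccc2ccc(=O)oc12
A2 | alternative 1 | 7,8-didehydro-2H-chromen-2-one (coumarin 7,8-aryne) | O=C1C=CC2=C(O1)C#CC=C2
A3 | alternative 1 | 2-[(1S,2S)-2-(7-methoxy-2-oxo-2H-chromen-6-yl)-1,4-dimethylcyclohex-3-en-1-yl]acetaldehyde | COc1cc2oc(=O)ccc2cc1[C@H]1C=C(C)CC[C@@]1(C)CC=O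
A4 | alternative 1 | ortho-quinone methide: 8-alkylidene-2H-chromene-2,7(8H)-dione carrying the cyclohexenylethylidene group from A3 (alkylidene geometry not defined) | COc1cc2oc(=O)ccc2cc1[C@H]1C=C(C)CC[C@@]1(C)CC=C1C(=O)C=CC2=C1OC(=O)C=C2
A5 | alternative 1 | 7-hydroxy-8-[(E)-2-[(1S,2S)-2-(7-methoxy-2-oxo-2H-chromen-6-yl)-1,4-dimethylcyclohex-3-en-1-yl]ethenyl]-2H-chromen-2-one (7-O-demethyl target) | COc1cc2oc(=O)ccc2cc1[C@H]1C=C(C)CC[C@@]1(C)/C=C/c1c(O)ccc2ccc(=O)oc12
A6 | alternative 2 | cis-1,4-dimethylcyclohexa-2,5-diene-1-carboxylic acid (methyl groups cis) | C[C@H]1C=C[C@](C)(C(=O)O)C=C1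
A7 | alternative 2 | 6-bromo-7-hydroxy-2H-chromen-2-one | O=c1ccc2cc(Br)c(O)cc2o1
A8 | alternative 2 | 6-bromo-2-oxo-2H-chromen-7-yl cis-1,4-dimethylcyclohexa-2,5-diene-1-carboxylate | C[C@H]1C=C[C@](C)(C(=O)Oc2cc3oc(=O)ccc3cc2Br)C=C1
A9 | alternative 2 | cis-fused tricyclic lactone with a conjugated diene in the carbocycle | C[C@@]12C=CC(C)=C[C@@H]1c1cc3ccc(=O)oc3cc1OC2=O
A10 | alternative 3 | (2R,3R)-3-(7-methoxy-2-oxo-2H-chromen-6-yl)-2-methyl-2-(3-methylbut-3-en-1-yl)pent-4-enal | COc1cc2oc(=O)ccc2cc1[C@@H](C=C)[C@@](C)(CCC(C)=C)C=O
A11 | alternative 3 | (1R,2R)-2-(7-methoxy-2-oxo-2H-chromen-6-yl)-1,4-dimethylcyclohex-3-ene-1-carbaldehyde (same compound as 32) | COc1cc2oc(=O)ccc2cc1[C@H]1C=C(C)CC[C@@]1(C)C=O
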